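## Retrosynthetic overview

1. Target ⇒ nucleophilic epoxidation of the half A enone and double ortho-chlorination of a bis-phenolic spiroketal enone (last two steps).
2. Spiroketal enone ⇒ open quinone bis-ketal diol: in one acid-triggered operation the C1'–OH and then the peri C8'–OH exchange onto C1, closing the oxolane and the 1,3-dioxane ring together; C1 is fixed by C1'.
3. Bis-ketal diol ⇒ C8–C1' bond by 1,2-addition of a lithiated naphthoquinone bis-ketal to an α,β-epoxy ketone (anti to the oxirane), then redox correction of C4'.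
4. Epoxy ketone ⇒ CBS desymmetrisation of the meso epoxide of bis-MOM naphthazarin; aryllithium ⇒ bromination and anodic bis-ketalisation of bis-MOM naphthalene-1,5-diol.
5. Ring order: half B oxirane → oxolane + 1,3-dioxane (one operation) → half A oxirane.

Assumption: locants C1–C8a (half A, ketone half; C1 = spiroketal carbon) and C1'–C8a' (half B, carbinol half; C1' = carbon bearing the bridging oxygen and C8) follow the naphthalene numbering of each half; cis/trans refer to the oxirane oxygen of the same ring; the adducts of steps 7 and 8 are 1:1 epimer mixtures at the mixed OMe/OMOM ketal carbon, which becomes C1 in step 9.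

## Route

Step 1
Reactants: 1 naphthalene-1,5-diol
Product: 2 1,5-bis(methoxymethoxy)naphthalene
Conditions: NaH, MOMCl, DMF, 0 °C → rt
Reagents that add atoms: chloromethyl methyl ether (MOMCl), COCCl
Why: Williamson O-alkylation (MOM protection) of both naphtholates; no stereocentre is formed.

Step 2
Reactants: 2 1,5-bis(methoxymethoxy)naphthalene
Product: 3 4-bromo-1,5-bis(methoxymethoxy)naphthalene
Conditions: NBS (1.0 equiv), MeCN, 0 °C → rt, dark
Reagents that add atoms: N-bromosuccinimide (NBS), O=C1CCC(=O)N1Br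
Why: Electrophilic aromatic bromination goes para to one OMOM group and peri to the other, as for 1,5-dimethoxynaphthalene, and one equivalent avoids the 4,8-dibromide.

Step 3
Reactants: 3 4-bromo-1,5-bis(methoxymethoxy)naphthalene
Product: 4 4-bromo-5,8,8-trimethoxy-1,5-bis(methoxymethoxy)-5,8-dihydronaphthalene (quinone bis-ketal; racemic at C5)
Conditions: Pt anode, Pt cathode, undivided cell, 1% KOH in MeOH, 0 °C, constant current, ca. 4.5 F/mol
Reagents that add atoms: methanol, CO
Why: Swenton-type anodic methoxylation (quinone bis-ketal synthesis) attacks the ring with the free para C–H at C8 and oxidises it on to the 5,8-bis-ketal while the bromo-bearing ring stays aromatic; the mixed ketal carbon forms racemic and is lost in step 9.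

Step 4
Reactants: 5 5,8-dihydroxynaphthalene-1,4-dione (naphthazarin)
Product: 6 5,8-bis(methoxymethoxy)naphthalene-1,4-dione
Conditions: MOMCl (4 equiv), i-Pr2NEt (5 equiv), CH2Cl2, 0 → 40 °C
Reagents that add atoms: chloromethyl methyl ether (MOMCl), COCCl
Why: O-alkylation of the two chelated peri phenols gives the benzenoid 5,8-diether of the 1,4-quinone, which keeps the molecule symmetric.

Step 5
Reactants: 6 5,8-bis(methoxymethoxy)naphthalene-1,4-dione
Product: 7 meso-(2R,3S)-2,3-epoxy-5,8-bis(methoxymethoxy)-2,3-dihydronaphthalene-1,4-dione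
Conditions: 30% aq. H2O2, Na2CO3, THF/H2O, 0 °C
Reagents that add atoms: hydrogen peroxide, OO
Why: Weitz–Scheffer nucleophilic epoxidation of the quinone C2=C3 bond gives the cis-fused oxirane, which is meso.

Step 6
Reactants: 7 meso-(2R,3S)-2,3-epoxy-5,8-bis(methoxymethoxy)-2,3-dihydronaphthalene-1,4-dione
Product: 8 (2R,3R,4R)-2,3-epoxy-4-hydroxy-5,8-bis(methoxymethoxy)-3,4-dihydronaphthalen-1(2H)-one (OH cis to the oxirane oxygen)
Conditions: (R)-1-methyl-3,3-diphenyl-tetrahydro-1H,3H-pyrrolo[1,2-c][1,3,2]oxazaborole [(R)-Me-CBS, 20 mol %], BH3·SMe2 (0.6 equiv), THF, −40 °C; MeOH, then aq. work-up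
Reagents that add atoms: none
Why: Corey–Bakshi–Shibata reduction desymmetrises the meso diketone, because catalyst control (aryl as the large group, as for 1-tetralone) and substrate control (hydride anti to the oxirane) are matched for only one of the two enantiotopic carbonyls, giving the (4R)-carbinol, which serves only to mark the other carbonyl for arylation.

Step 7
Reactants: 4 4-bromo-5,8,8-trimethoxy-1,5-bis(methoxymethoxy)-5,8-dihydronaphthalene; 8 (2R,3R,4R)-2,3-epoxy-4-hydroxy-5,8-bis(methoxymethoxy)-3,4-dihydronaphthalen-1(2H)-one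
Product: 10 1-[5,5,8-trimethoxy-4,8-bis(methoxymethoxy)-5,8-dihydronaphthalen-1-yl]-2,3-epoxy-5,8-bis(methoxymethoxy)-1,2,3,4-tetrahydronaphthalene-1,4-diol (aryl trans; both OH cis to the oxirane oxygen), via aryllithium 9 (not isolated)
Conditions: 4 (1.2 equiv), n-BuLi, THF, −78 °C; then lithium alkoxide of 8 [LiN(SiMe3)2, THF, −78 °C], −78 → −40 °C; pH 7 buffer
Reagents that add atoms: none
Why: Bromine–lithium exchange followed by 1,2-addition of the aryllithium to the non-enolisable aryl ketone from the face anti to the oxirane oxygen (Felkin–Anh-type control) sets C1' with the aryl group trans and the OH cis to the epoxide, and forms the C8–C1' bond.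

Step 8
Reactants: 10 the cis,cis-diol of step 7
Product: 12 C4 epimer of 10 (1-OH cis; 4-OH trans to the oxirane oxygen), via hydroxy ketone 11 (not isolated)
Conditions: (n-Pr4N)RuO4 (5 mol %), N-methylmorpholine N-oxide (NMO), 4 Å MS, CH2Cl2, rt; filter, concentrate; then NaBH4, THF/MeOH, −78 → −40 °C
Reagents that add atoms: none
Why: Ley–Griffith oxidation erases the marker carbinol, and NaBH4 then reduces the C4' ketone from the face of the C1' alkoxide (alkoxide-assisted delivery, opposite the pseudo-axial C1' aryl group), so the C4'–OH ends trans to the epoxide and to the C1' oxygen as in the target.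

Step 9
Reactants: 12 the diol of step 8
Product: 14 spiroketal enone (C2=C3–C4=O enone; C1 ketal oxygens bound to C1' and C8'; C8–C1' bond; half B oxirane cis to the C1'–O bond; C4'-OH trans to that oxirane; 5-OH and 5'-OH free), via cyclic methyl ketal 13 (not isolated)
Conditions: CF3CO2H/CH2Cl2/H2O (10:88:2), 0 °C → rt; aq. NaHCO3
Reagents that add atoms: water, O
Why: Proposed new method: aqueous CF3CO2H first ionises the doubly activated OMe/OMOM ketal at C1; the neighbouring tertiary C1'–OH traps the oxocarbenium ion (oxolane ring, 13); the C4 dimethyl ketal hydrolyses to the enone; the aryl MOM ethers are cleaved; and the freed peri C8'–OH replaces the last C1–OMe through a second oxocarbenium ion to close the 1,3-dioxane ring; only one bridged ketal is possible for the fixed C1' centre, so C1 is set by it; the closest known reaction types are acid-catalysed transketalisation of keto diols to bicyclic ketals and the acid mono-hydrolysis of Swenton quinone bis-ketals.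

Step 10
Reactants: 14 spiroketal enone
Product: 15 6,6'-dichloro spiroketal enone
Conditions: NCS (2.1 equiv), i-Pr2NH (10 mol %), CH2Cl2, 0 °C → rt
Reagents that add atoms: N-chlorosuccinimide (NCS), O=C1CCC(=O)N1Cl
Why: Amine-catalysed electrophilic ortho-chlorination of phenols puts chlorine at C6 and C6', because each para position is blocked (C8 and the C8' ketal oxygen) and the C4 carbonyl also directs to C6.

Step 11
Reactants: 15 6,6'-dichloro spiroketal enone
Product: 16 target CNP0289684.3
Conditions: t-BuOOH (in decane), 1,5,7-triazabicyclo[4.4.0]dec-5-ene, toluene/CH2Cl2, 0 °C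
Reagents that add atoms: tert-butyl hydroperoxide, CC(C)(C)OO
Why: Weitz–Scheffer nucleophilic epoxidation: t-BuOO− adds to C2 of the quinone-monoketal enone from the face opposite the axial C1–O–C8' bond and the half B arene above it, giving the oxirane cis to the C1–O–C1' oxygen while the half B epoxide, carbinol and aryl chlorides are untouched.

## Compound list

1 | naphthalene-1,5-diol | Oc1cccc2c(O)cccc12 | starting material
2 | 1,5-bis(methoxymethoxy)naphthalene | COCOc1cccc2c(OCOC)cccc12 | intermediate
3 | 4-bromo-1,5-bis(methoxymethoxy)naphthalene | COCOc1ccc(Br)c2c(OCOC)cccc12 | intermediate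
4 | 4-bromo-5,8,8-trimethoxy-1,5-bis(methoxymethoxy)-5,8-dihydronaphthalene (racemic at C5) | COCOc1ccc(Br)c2c1C(OC)(OC)C=CC2(OC)OCOC | intermediate
5 | 5,8-dihydroxynaphthalene-1,4-dione (naphthazarin) | O=C1C=CC(=O)c2c(O)ccc(O)c12 | starting material
6 | 5,8-bis(methoxymethoxy)naphthalene-1,4-dione | O=C1C=CC(=O)c2c(OCOC)ccc(OCOC)c12 | intermediate
7 | meso-(2R,3S)-2,3-epoxy-5,8-bis(methoxymethoxy)-2,3-dihydronaphthalene-1,4-dione | O=C1[C@@H]2O[C@@H]2C(=O)c2c(OCOC)ccc(OCOC)c12 | intermediate
8 | (2R,3R,4R)-2,3-epoxy-4-hydroxy-5,8-bis(methoxymethoxy)-3,4-dihydronaphthalen-1(2H)-one (OH cis to oxirane O) | O=C1[C@@H]2O[C@@H]2[C@H](O)c2c(OCOC)ccc(OCOC)c12 | intermediate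
9 | 5,5,8-trimethoxy-4,8-bis(methoxymethoxy)-5,8-dihydronaphthalen-1-yllithium | [Li]c1ccc(OCOC)c2c1C(OC)(OCOC)C=CC2(OC)OC | intermediate
10 | 1-aryl-2,3-epoxy-5,8-bis(methoxymethoxy)-1,2,3,4-tetrahydronaphthalene-1,4-diol, aryl = 5,5,8-trimethoxy-4,8-bis(methoxymethoxy)-5,8-dihydronaphthalen-1-yl; aryl trans, 1-OH and 4-OH cis to oxirane O | O[C@]1(c2ccc(OCOC)c3c2C(OC)(OCOC)C=CC3(OC)OC)[C@@H]2O[C@@H]2[C@H](O)c2c(OCOC)ccc(OCOC)c21 | intermediate
11 | 4-aryl-2,3-epoxy-4-hydroxy-5,8-bis(methoxymethoxy)-3,4-dihydronaphthalen-1(2H)-one (same aryl; aryl trans, OH cis to oxirane O) | O[C@]1(c2ccc(OCOC)c3c2C(OC)(OCOC)C=CC3(OC)OC)[C@@H]2O[C@@H]2C(=O)c2c(OCOC)ccc(OCOC)c21 | intermediate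
12 | C4 epimer of 10 (aryl trans, 1-OH cis, 4-OH trans to oxirane O) | O[C@]1(c2ccc(OCOC)c3c2C(OC)(OCOC)C=CC3(OC)OC)[C@@H]2O[C@@H]2[C@@H](O)c2c(OCOC)ccc(OCOC)c21 | intermediate
13 | oxolane-closed methyl ketal: C1(OMe)–O–C1' bridge, C2=C3–C4=O enone, three aryl OMOM groups, C4'-OH (epimers at C1) | COCOc1ccc2c3c1C(=O)C=CC3(OC)O[C@@]21[C@@H]3O[C@@H]3[C@@H](O)c3c(OCOC)ccc(OCOC)c31 | intermediate
14 | spiroketal enone: dechloro 2,3-didehydro precursor of the target (half B oxirane, C4'-OH, 5-OH, 5'-OH) | O=C1c2c(O)ccc3c2[C@@]2(Oc4ccc(O)c5c4[C@]3(O2)[C@@H]2O[C@@H]2[C@H]5O)C=C1 | intermediate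
15 | 6,6'-dichloro spiroketal enone | O=C1c2c(O)c(Cl)cc3c2[C@@]2(Oc4cc(Cl)c(O)c5c4[C@]3(O2)[C@@H]2O[C@@H]2[C@H]5O)C=C1 | intermediate
16 | CNP0289684.3: 6,6'-dichloro-2,3:2',3'-bis-epoxy-4-oxo-4',5,5'-triol spiroketal (C1 ketal to O–C1' and O–C8'; C8–C1' bond; both oxiranes cis to the C1–O–C1' oxygen; C4'-OH trans to the half B oxirane) | O=C1c2c(O)c(Cl)cc3c2[C@@]2(Oc4cc(Cl)c(O)c5c4[C@]3(O2)[C@@H]2O[C@@H]2[C@H]5O)[C@@H]2O[C@H]12 | target

## Step count and weak points

Total step count: 11. Longest linear sequence: 8 steps (1→2→3→4→10→12→14→15→16, or 5→6→7→8→10→12→14→15→16).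

Steps most likely to fail: step 9, step 7 and step 8.

Step 9 (the acid cascade may stall at the methyl ketal, ionise C1' or open the oxirane). Fallback: close the two rings one at a time under non-equilibrating conditions. It sets out from 12. Buffered aqueous AcOH in acetone unravels only the bis-ketal and gives cyclic methyl ketal 13, now isolated. Me3SiOTf/2,2'-bipyridyl in MeCN, then water, removes the three aryl MOM groups without protic acid and gives the triphenol methyl ketal F6. Catalytic BF3·OEt2 in CH2Cl2 at −40 °C then ionises the C1–OMe bond, and the C8'–OH closes the dioxane ring in a glycosylation-type step. The fallback comes back to the route at 14.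

Step 7 (the peri-ketal aryllithium 9 may be too hindered to add to 8). Fallback: make the C8–C1' bond before the ketal carbon exists and raise the oxidation level of half A afterwards. It sets out from 3 (with 8). Bromide 3 and n-BuLi give 4-lithio-1,5-bis(methoxymethoxy)naphthalene F1. F1 adds to the lithium alkoxide of 8 anti to the oxirane and gives the cis,cis-diol with an unoxidised naphthyl group F2. Oxidation with (n-Pr4N)RuO4/NMO gives the hydroxy ketone F3, whose half B arene is now deactivated by the aryl ketone. Anodic oxidation in KOH/MeOH (as in step 3) then converts only the naphthyl ring with the free para C–H into the bis-ketal. The fallback comes back to the route at 11, which is reduced as in step 8.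

Step 8 (NaBH4 may attack 11 anti to the oxirane and return 10). Fallback: set C4' by SN2 inversion before the union instead of by reduction after it. It sets out from 8. A Mitsunobu reaction (4-nitrobenzoic acid, PPh3, DIAD, THF) gives the inverted (2R,3R,4S)-4-nitrobenzoate F4. K2CO3 in MeOH at 0 °C gives the trans hydroxy epoxy ketone F5. Its lithium alkoxide takes up aryllithium 9 under the conditions of step 7. The fallback comes back to the route at 12.

Further compounds

F1 | step 7 | 4-lithio-1,5-bis(methoxymethoxy)naphthalene | [Li]c1ccc(OCOC)c2cccc(OCOC)c12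
F2 | step 7 | 1-[4,8-bis(methoxymethoxy)naphthalen-1-yl]-2,3-epoxy-5,8-bis(methoxymethoxy)-1,2,3,4-tetrahydronaphthalene-1,4-diol (aryl trans, both OH cis to oxirane O) | O[C@]1(c2ccc(OCOC)c3cccc(OCOC)c23)[C@@H]2O[C@@H]2[C@H](O)c2c(OCOC)ccc(OCOC)c21
F3 | step 7 | 4-[4,8-bis(methoxymethoxy)naphthalen-1-yl]-2,3-epoxy-4-hydroxy-5,8-bis(methoxymethoxy)-3,4-dihydronaphthalen-1(2H)-one (aryl trans, OH cis to oxirane O) | O[C@]1(c2ccc(OCOC)c3cccc(OCOC)c23)[C@@H]2O[C@@H]2C(=O)c2c(OCOC)ccc(OCOC)c21
F4 | step 8 | (2R,3R,4S)-2,3-epoxy-5,8-bis(methoxymethoxy)-1-oxo-1,2,3,4-tetrahydronaphthalen-4-yl 4-nitrobenzoate (ester trans to oxirane O) | O=C1[C@@H]2O[C@@H]2[C@@H](OC(=O)c3ccc(cc3)[N+](=O)[O-])c2c(OCOC)ccc(OCOC)c12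
F5 | step 8 | (2R,3R,4S)-2,3-epoxy-4-hydroxy-5,8-bis(methoxymethoxy)-3,4-dihydronaphthalen-1(2H)-one (OH trans to oxirane O) | O=C1[C@@H]2O[C@@H]2[C@@H](O)c2c(OCOC)ccc(OCOC)c12
F6 | step 9 | triphenol methyl ketal: 13 without its three MOM groups (epimers at C1) | Oc1ccc2c3c1C(=O)C=CC3(OC)O[C@@]21[C@@H]3O[C@@H]3[C@@H](O)c3c(O)ccc(O)c31
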